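## Structural features

The target is a 2-arylbenzofuran: a benzene ring (ring A, C3a–C7a) fused to a furan that carries a 2-hydroxy-4-methoxyphenyl group (ring B) on C2 through a biaryl bond and a methoxy group on C3. Ring A bears a 3-methylbut-2-enyl (prenyl) chain on C5 and a free hydroxyl on the neighbouring C6; C4 and C7 are unsubstituted. The molecule has no stereocentre and is achiral, so no configuration has to be set or protected. The fragile elements are the ortho-prenylphenol pair on C5/C6 (acid closes it to a dimethylchroman, and its trisubstituted alkene rules out hydrogenolysis), the electron-rich 3-methoxybenzofuran core and the two free phenols. The real difficulty is regiochemical: the prenyl group must sit on C5 and not on C7, and four oxygen atoms must be told apart as two methyl ethers and two phenols. The key step uses the C4–C5–C6 triad of ring A: in a benzannulation onto a preformed furan, C4 comes from a ketene carbon, C5 (with the prenyl group) from the nucleophilic carbon of a siloxyalkyne and C6 from its oxygen-bearing carbon. The C5/C6 pattern is therefore fixed by the polarity of the alkyne, while the furan already holds ring B on C2 and the methoxy group on C3.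

## Logic of the disconnections

23 ⇒ 22 ⇒ 21. The O–Si bond at C6 and the O–CH2 bond of the acetal on ring B are the last bonds to be cut in the forward sense. Both phenols must stay masked through the ketene chemistry and the sulfonylation of C4–OH. The cut removes nothing from the skeleton. The demand is on the order of events: the acetal is removed with acid while C6–O is still silylated, so the prenyl group has no free ortho-phenol to cyclise onto, and the silyl group is then removed with fluoride under non-acidic conditions.

21 ⇒ 20 ⇒ 19. The C4–H bond is traced back to a C4–O bond. The benzannulation necessarily delivers C4 as a phenol, and it is the only free hydroxyl in 19, so it can be activated selectively. The forward steps must reduce a sulfonate flanked by the prenyl chain and the ring fusion without touching the alkene, the acetal or the silyl ether.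

19 ⇒ 10 + 14. The bonds C4–C5, C6–C7 and C3a–C4 are cut, and C7–C7a is traced back to an acyl–furan bond (it forms by a 1,2-shift). This removes ring A and divides the molecule into a furan that already carries ring B and the C3 methoxy group, and a seven-carbon alkyne that carries the prenyl group and the C6 oxygen. The forward step needs a regioselective ketene–alkyne addition, a free furan position next to the acyl group, and protecting groups inert to light, ketenes and 80 °C.

14 ⇒ 11. The alkyne is traced back to an ester by removal of one carbon between the prenyl-bearing carbon and the oxygen-bearing carbon. The ester is commercial and already contains the prenyl unit. The forward step requires carbonyl addition to outrun deprotonation of the doubly activated CH2 group.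

10 ⇒ 8. The bond between the carbonyl carbon and the diazo carbon is cut, leaving a carboxylic acid. The acid must be activated under neutral conditions because of the acetal and the electron-rich furan.

8 ⇒ 6. The C4(furan)–OMe bond is cut back to C–Br and the acid to its methyl ester. Bromine is the placeholder for the methoxy group. The forward step uses hot methoxide and then hydroxide, so the ring B oxygen must carry a base-stable, non-silyl group; it must not be free, because a free phenoxide could arylate intramolecularly at the same C–Br bond.

6 ⇒ 2 + 3. The biaryl bond between furan C5 and ring B is cut. The α-bromine of 3 is the more reactive of the two, so the coupling can be site-selective. The demand is mono-coupling at C5 with an organometallic that tolerates the ester.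

2 ⇒ 1. The O–CH2 bond of the acetal is cut, leaving a commercial bromophenol that already has the bromine para to the methoxy group and ortho to the hydroxyl.

## Other disconnections considered

Alternative 1: The cut is at O1–C2 and C2–C3, so that C2 arrives as a one-carbon unit carrying ring B. In the forward key step the benzylic ylide made from sulfonium salt A2 with a hindered amide base would acylate at the carbonyl of the masked salicylate A1. The ketal carbon would leave as a ketone, and the freed phenoxide would displace the diaryl sulfide at the same carbon to close the furanone ring of A3 (racemic at C2).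
- In its favour: it is a convergent, polar process without light or a diazo compound. Every oxygen of A3 is wanted, so no deoxygenation is needed; on these points it is better than the chosen plan.
- Against it: the prenyl group of A1 has to be placed by substitution on a resorcinol-type arene, where the position between the two oxygens competes. In the chosen plan the alkyne polarity fixes the pattern.
- The electron-rich benzylic sulfonium salt A2 is prone to ionisation. The acylated ylide is a stabilised carbanion and needs a proton transfer before the displacement can occur.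
- A3 must then be O-methylated at C3 in competition with C-methylation at C2. Its two acetals must be removed with acid while the C6 hydroxyl next to the prenyl group becomes free, which is the chroman risk that the chosen route avoids by keeping C6 silylated during the acid step.
- Comparison: the key step forms two bonds and one ring, against four bonds and one ring. The step count is expected to be about equal.

Alternative 2: The cut is at C2=C3. In the forward key step a hindered amide base would convert the α-methoxybenzylphosphonium salt A4 into its ylide, which would attack the neighbouring aryl ester carbonyl and lose the phosphine oxide, closing the furan ring to A5.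
- In its favour: the 3-methoxybenzofuran is formed directly in its aromatic form, and A5 is one fluoride step from 23. The end game is shorter than in the chosen plan and no surplus oxygen is made; on both points it is better.
- Against it: A4 is a demanding precursor. The α-methoxy phosphonium unit can ionise to an oxocarbenium ion and has to be made in the presence of an aryl ester and two aryl silyl ethers.
- The ester carbonyl, flanked by an ortho silyloxy group and deactivated by a para methoxy group, is a poor electrophile. The base may instead cleave the ester or a silyl ether.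
- Ring A again needs its prenyl group placed by aromatic substitution.
- Comparison: the key step forms one bond and one ring, and the work moves into a longer linear preparation of A4. Regiocontrol is less secure than in the chosen plan; the overall step count is probably equal.

Alternative 3: The cut is at C3a–C7a and C6–C7. On heating, the acylfuran A6 would add its tethered ethynyl ether across furan positions 2 and 5, and the oxygen bridge would open to the phenol, giving A7 (racemic at C2).
- In its favour: two rings are closed in one step and the C6 hydroxyl comes from the furan oxygen, so nothing has to be removed afterwards. On ring count and atom economy it is better than the chosen plan.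
- Against it: the benzylic ethynyl ether of A6 is expected to undergo sigmatropic rearrangement to a ketene at temperatures below those that a cycloaddition of an electron-poor acylfuran through a three-atom tether needs.
- Making an ethynyl ether next to an enolisable α-aryl ketone requires strongly basic steps.
- A furan with acyl and prenyl groups in a 2,4-relationship is not a simple starting point.
- A7 has a free C6 phenol that would be methylated before the C3 enol, so extra protection is needed.
- Comparison: it is more ambitious in bond construction, but weaker than the chosen plan in precursor access and in the steps after the key step.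

Key step: step 6

Remark on the chemistry: an aryl silyl ether on ring B would not survive the hot methoxide and hydroxide needed to place the C3 methoxy group and free the acid, so ring B is carried as its methoxymethyl ether from step 1; the carbon skeletons of the benzannulation precursor 10 and product 19 are unchanged.
Assumption: compounds 1, 3 and 11 are purchased.

## Route

Step 1
Reactants: 1 2-bromo-5-methoxyphenol
Product: 2 1-bromo-4-methoxy-2-(methoxymethoxy)benzene
Conditions: MOMCl, i-Pr2NEt, CH2Cl2, 0 °C → rt
Reagents that add atoms: chloromethyl methyl ether, COCCl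
Why: O-alkylation of the phenol to its methoxymethyl acetal; this group survives the organolithium, hot methoxide, hydroxide, ketene and palladium steps and is removed later with dilute acid.

Step 2
Reactants: 2 1-bromo-4-methoxy-2-(methoxymethoxy)benzene; 3 methyl 4,5-dibromofuran-2-carboxylate
Product: 6 methyl 4-bromo-5-[4-methoxy-2-(methoxymethoxy)phenyl]furan-2-carboxylate, via aryllithium 4 (not isolated), via arylzinc chloride 5 (not isolated)
Conditions: n-BuLi, THF, −78 °C; ZnCl2, −78 °C → rt; then 3, Pd(PPh3)4 (5 mol %), THF, rt → 50 °C
Reagents that add atoms: none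
Why: Bromine–lithium exchange and transmetalation give an arylzinc that tolerates the ester; the Negishi coupling should occur at C5 of 3 because zerovalent palladium inserts faster into the C–Br bond α to the ring oxygen and conjugated with the ester, and one equivalent of 5 limits double coupling.

Step 3
Reactants: 6 methyl 4-bromo-5-[4-methoxy-2-(methoxymethoxy)phenyl]furan-2-carboxylate
Product: 8 4-methoxy-5-[4-methoxy-2-(methoxymethoxy)phenyl]furan-2-carboxylic acid, via methyl ester 7 (not isolated)
Conditions: NaOMe, CuI (20 mol %), MeOH–NMP, 100 °C; then H2O, 60 °C; 1 M HCl to pH 4, 0 °C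
Reagents that add atoms: sodium methoxide, [Na+].[O-]C; water, O
Why: Ullmann-type CuI-catalysed methoxylation of the heteroaryl bromide, with the ring B oxygen capped so that it cannot arylate intramolecularly; added water then saponifies the methyl ester in the same pot, and cold, brief acidification spares the acetal.

Step 4
Reactants: 8 4-methoxy-5-[4-methoxy-2-(methoxymethoxy)phenyl]furan-2-carboxylic acid
Product: 10 2-diazo-1-[4-methoxy-5-[4-methoxy-2-(methoxymethoxy)phenyl]furan-2-yl]ethanone, via acid chloride 9 (not isolated)
Conditions: Me2C=C(Cl)NMe2, CH2Cl2, 0 °C → rt; then CH2N2 (excess), Et2O, 0 °C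
Reagents that add atoms: diazomethane, C=[N+]=[N-]
Why: The α-chloroenamine makes the acid chloride without releasing HCl, which protects the acetal and the electron-rich furan; acylation of diazomethane (first stage of the Arndt–Eistert sequence) gives the diazoketone, and the excess reagent removes HCl so that no chloromethyl ketone forms.

Step 5
Reactants: 11 ethyl 4-methylpent-3-enoate
Product: 14 triisopropyl[(5-methylhex-4-en-1-yn-1-yl)oxy]silane, via dibromo enolate 12 (not isolated), via lithium ynolate 13 (not isolated)
Conditions: CH2Br2, lithium 2,2,6,6-tetramethylpiperidide, THF, −78 °C; LiN(SiMe3)2; n-BuLi, −78 °C → rt; i-Pr3SiCl, −78 °C → rt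
Reagents that add atoms: dibromomethane, BrCBr; chlorotriisopropylsilane, CC(C)[Si](Cl)(C(C)C)C(C)C
Why: Kowalski ester homologation: LiCHBr2, made in the presence of the ester, adds to the carbonyl; the derived dibromo enolate 12 undergoes bromine–lithium exchange and 1,2-shift to ynolate 13, and the bulky silyl chloride reacts at oxygen to give the siloxyalkyne.

Step 6
Reactants: 10 2-diazo-1-[4-methoxy-5-[4-methoxy-2-(methoxymethoxy)phenyl]furan-2-yl]ethanone; 14 triisopropyl[(5-methylhex-4-en-1-yn-1-yl)oxy]silane
Product: 19 3-methoxy-2-[4-methoxy-2-(methoxymethoxy)phenyl]-5-(3-methylbut-2-enyl)-6-(triisopropylsilyloxy)benzofuran-4-ol, via furylketene 15 (not isolated), via furylcyclobutenone 16 (not isolated), via dienylketene 17 (not isolated), via cyclohexadienone tautomer 18 (not isolated)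
Conditions: 14 (1.3 equiv), hν (Pyrex, ca. 300–350 nm), ClCH2CH2Cl, rt; then 80 °C
Reagents that add atoms: none
Why: This is the second-generation Danheiser benzannulation (α-diazo ketone plus siloxyalkyne), and its closest known form is the reaction of aryl and heteroaryl diazomethyl ketones. Light expels N2 from 10 and the Wolff shift moves the furyl group to the former diazo carbon, giving furylketene 15 at a low steady concentration that disfavours dimerisation. The ketene adds 14 in a [2+2] cycloaddition to give cyclobutenone 16; the selectivity the step needs is the regiochemistry of this addition, and the polarised siloxyalkyne secures it because its prenyl-bearing carbon β to oxygen bonds to the electrophilic ketene carbonyl carbon, which puts prenyl on C5 and the silyloxy group on C6. The alkyne reacts in preference to the prenyl alkene because the ynol ether π bond is far more nucleophilic. On warming, 16 opens reversibly by four-electron conrotatory cleavage to dienylketene 17, and only the isomer with the furyl group turned toward the ketene can react further. Ring A is closed by a thermal six-electron disrotatory electrocyclisation in which the ketene carbon bonds to furan C3, the only free position next to the side chain, giving 18; a proton shift then restores both aromatic rings as phenol 19. No stereocentre remains in 19, because the sp3 carbons of 16 and 18 are transient and racemic. The acetal and the silicon–oxygen bonds are inert to ketenes, to the light used and to 80 °C, and the new C4 hydroxyl, flanked by the prenyl group and the ring fusion, is too hindered to be acylated readily by remaining ketene.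

Step 7
Reactants: 19 3-methoxy-2-[4-methoxy-2-(methoxymethoxy)phenyl]-5-(3-methylbut-2-enyl)-6-(triisopropylsilyloxy)benzofuran-4-ol
Product: 20 3-methoxy-2-[4-methoxy-2-(methoxymethoxy)phenyl]-5-(3-methylbut-2-enyl)-6-(triisopropylsilyloxy)benzofuran-4-yl trifluoromethanesulfonate
Conditions: Tf2O, pyridine, CH2Cl2, 0 °C
Reagents that add atoms: trifluoromethanesulfonic anhydride, O=S(=O)(OS(=O)(=O)C(F)(F)F)C(F)(F)F
Why: O-sulfonylation of the only free hydroxyl; pyridine buffers the medium so that the prenyl alkene, the acetal and the aryl silyl ether are not exposed to strong acid.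

Step 8
Reactants: 20 3-methoxy-2-[4-methoxy-2-(methoxymethoxy)phenyl]-5-(3-methylbut-2-enyl)-6-(triisopropylsilyloxy)benzofuran-4-yl trifluoromethanesulfonate
Product: 21 triisopropyl[[3-methoxy-2-[4-methoxy-2-(methoxymethoxy)phenyl]-5-(3-methylbut-2-enyl)benzofuran-6-yl]oxy]silane
Conditions: Pd(OAc)2 (10 mol %), 1,3-bis(diphenylphosphino)propane, HCO2H, Et3N, DMF, 80 °C
Reagents that add atoms: none
Why: Palladium-catalysed formate reduction of an aryl triflate (oxidative addition, formate-to-hydride exchange with loss of CO2, reductive elimination); the chelating diphosphine suits hindered, electron-rich triflates, and the homogeneous, amine-buffered conditions leave the trisubstituted alkene, the acetal and the silyl ether alone.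

Step 9
Reactants: 21 triisopropyl[[3-methoxy-2-[4-methoxy-2-(methoxymethoxy)phenyl]-5-(3-methylbut-2-enyl)benzofuran-6-yl]oxy]silane
Product: 22 5-methoxy-2-[3-methoxy-5-(3-methylbut-2-enyl)-6-(triisopropylsilyloxy)benzofuran-2-yl]phenol
Conditions: HCl (cat.), MeOH–THF, 40 °C
Reagents that add atoms: none
Why: Acid-catalysed methanolysis of the aryl methoxymethyl acetal; the C6 oxygen is still silylated, so the prenyl group has no free ortho-phenol to cyclise onto, and an aryl triisopropylsilyl ether is stable to dilute methanolic acid.

Step 10
Reactants: 22 5-methoxy-2-[3-methoxy-5-(3-methylbut-2-enyl)-6-(triisopropylsilyloxy)benzofuran-2-yl]phenol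
Product: 23 2-(2-hydroxy-4-methoxyphenyl)-3-methoxy-5-(3-methylbut-2-enyl)benzofuran-6-ol
Conditions: Bu4NF, THF, 0 °C; aq. NH4Cl
Reagents that add atoms: none
Why: Fluoride cleavage of the aryl silyl ether under non-acidic conditions, so the ortho-prenylphenol is released without cyclisation; the mild ammonium chloride quench reprotonates the phenoxide.

## Compound list

1 | 2-bromo-5-methoxyphenol | COc1ccc(Br)c(O)c1 | starting material
2 | 1-bromo-4-methoxy-2-(methoxymethoxy)benzene | COCOc1cc(OC)ccc1Br | intermediate
3 | methyl 4,5-dibromofuran-2-carboxylate | COC(=O)c1cc(Br)c(Br)o1 | starting material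
4 | [4-methoxy-2-(methoxymethoxy)phenyl]lithium (not isolated) | [Li]c1ccc(OC)cc1OCOC | intermediate
5 | chloro[4-methoxy-2-(methoxymethoxy)phenyl]zinc (not isolated) | Cl[Zn]c1ccc(OC)cc1OCOC | intermediate
6 | methyl 4-bromo-5-[4-methoxy-2-(methoxymethoxy)phenyl]furan-2-carboxylate | COC(=O)c1cc(Br)c(-c2ccc(OC)cc2OCOC)o1 | intermediate
7 | methyl 4-methoxy-5-[4-methoxy-2-(methoxymethoxy)phenyl]furan-2-carboxylate (not isolated) | COC(=O)c1cc(OC)c(-c2ccc(OC)cc2OCOC)o1 | intermediate
8 | 4-methoxy-5-[4-methoxy-2-(methoxymethoxy)phenyl]furan-2-carboxylic acid | OC(=O)c1cc(OC)c(-c2ccc(OC)cc2OCOC)o1 | intermediate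
9 | 4-methoxy-5-[4-methoxy-2-(methoxymethoxy)phenyl]furan-2-carbonyl chloride (not isolated) | ClC(=O)c1cc(OC)c(-c2ccc(OC)cc2OCOC)o1 | intermediate
10 | 2-diazo-1-[4-methoxy-5-[4-methoxy-2-(methoxymethoxy)phenyl]furan-2-yl]ethanone | [N-]=[N+]=CC(=O)c1cc(OC)c(-c2ccc(OC)cc2OCOC)o1 | intermediate
11 | ethyl 4-methylpent-3-enoate | CCOC(=O)CC=C(C)C | starting material
12 | lithium 1,1-dibromo-5-methylhexa-1,4-dien-2-olate (not isolated) | [Li+].[O-]C(=C(Br)Br)CC=C(C)C | intermediate
13 | lithium 5-methylhex-4-en-1-yn-1-olate (not isolated) | [Li+].[O-]C#CCC=C(C)C | intermediate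
14 | triisopropyl[(5-methylhex-4-en-1-yn-1-yl)oxy]silane | CC(C)=CCC#CO[Si](C(C)C)(C(C)C)C(C)C | intermediate
15 | 2-[4-methoxy-5-[4-methoxy-2-(methoxymethoxy)phenyl]furan-2-yl]ethen-1-one (not isolated) | O=C=Cc1cc(OC)c(-c2ccc(OC)cc2OCOC)o1 | intermediate
16 | 4-[4-methoxy-5-[4-methoxy-2-(methoxymethoxy)phenyl]furan-2-yl]-2-(3-methylbut-2-enyl)-3-(triisopropylsilyloxy)cyclobut-2-en-1-one (racemic, not isolated) | O=C1C(CC=C(C)C)=C(O[Si](C(C)C)(C(C)C)C(C)C)C1c1cc(OC)c(-c2ccc(OC)cc2OCOC)o1 | intermediate
17 | (3E)-4-[4-methoxy-5-[4-methoxy-2-(methoxymethoxy)phenyl]furan-2-yl]-2-(3-methylbut-2-enyl)-3-(triisopropylsilyloxy)buta-1,3-dien-1-one (not isolated) | O=C=C(CC=C(C)C)/C(O[Si](C(C)C)(C(C)C)C(C)C)=C\c1cc(OC)c(-c2ccc(OC)cc2OCOC)o1 | intermediate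
18 | 3-methoxy-2-[4-methoxy-2-(methoxymethoxy)phenyl]-5-(3-methylbut-2-enyl)-6-(triisopropylsilyloxy)-3aH-benzofuran-4-one (racemic, not isolated) | O=C1C(CC=C(C)C)=C(O[Si](C(C)C)(C(C)C)C(C)C)C=C2OC(-c3ccc(OC)cc3OCOC)=C(OC)C12 | intermediate
19 | 3-methoxy-2-[4-methoxy-2-(methoxymethoxy)phenyl]-5-(3-methylbut-2-enyl)-6-(triisopropylsilyloxy)benzofuran-4-ol | COc1ccc(-c2oc3cc(O[Si](C(C)C)(C(C)C)C(C)C)c(CC=C(C)C)c(O)c3c2OC)c(OCOC)c1 | intermediate
20 | 3-methoxy-2-[4-methoxy-2-(methoxymethoxy)phenyl]-5-(3-methylbut-2-enyl)-6-(triisopropylsilyloxy)benzofuran-4-yl trifluoromethanesulfonate | COc1ccc(-c2oc3cc(O[Si](C(C)C)(C(C)C)C(C)C)c(CC=C(C)C)c(OS(=O)(=O)C(F)(F)F)c3c2OC)c(OCOC)c1 | intermediate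
21 | triisopropyl[[3-methoxy-2-[4-methoxy-2-(methoxymethoxy)phenyl]-5-(3-methylbut-2-enyl)benzofuran-6-yl]oxy]silane | COc1ccc(-c2oc3cc(O[Si](C(C)C)(C(C)C)C(C)C)c(CC=C(C)C)cc3c2OC)c(OCOC)c1 | intermediate
22 | 5-methoxy-2-[3-methoxy-5-(3-methylbut-2-enyl)-6-(triisopropylsilyloxy)benzofuran-2-yl]phenol | COc1ccc(-c2oc3cc(O[Si](C(C)C)(C(C)C)C(C)C)c(CC=C(C)C)cc3c2OC)c(O)c1 | intermediate
23 | 2-(2-hydroxy-4-methoxyphenyl)-3-methoxy-5-(3-methylbut-2-enyl)benzofuran-6-ol (achiral) | COc1ccc(-c2oc3cc(O)c(CC=C(C)C)cc3c2OC)c(O)c1 | target

## Step count and least certain steps

Total step count: 10. Longest linear sequence: 9 steps (steps 1, 2, 3, 4, 6, 7, 8, 9 and 10, from 1); step 5 is a one-step side branch from 11.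

Step 6 (key step). The most likely failure is an inefficient photochemical Wolff rearrangement, because the 2-arylfuran chromophore of 10 and of 19 competes for the light and carbene-type side reactions at the prenyl alkene or the furan can intervene. The sequence may also stall before ring closure, since the six-electron step must dearomatise the furan.
Fallback: the ketene is made thermally. Setting out from 10, a silver-catalysed Wolff rearrangement in water (PhCO2Ag, Et3N, THF–H2O; Arndt–Eistert homologation) should give 2-[4-methoxy-5-[4-methoxy-2-(methoxymethoxy)phenyl]furan-2-yl]acetic acid F1. The same α-chloroenamine as in step 4 converts it into 2-[4-methoxy-5-[4-methoxy-2-(methoxymethoxy)phenyl]furan-2-yl]acetyl chloride F2. Slow addition of Et3N to F2 and 14 in toluene generates 15 by dehydrochlorination without light, and the route is rejoined at 16 and, after heating, at 19.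

Step 5. The CH2 group of 11 is both α to the ester and allylic, so deprotonation by the amide base or by LiCHBr2 can outrun carbonyl addition. That would lead to recovered or double-bond-shifted ester and poor conversion to the ynolate.
Fallback: the ynolate is made by oxidation of an acetylide instead of by ester homologation. Setting out from 11, i-Bu2AlH at −78 °C gives 4-methylpent-3-enal F3, which is used crude. Corey–Fuchs olefination (CBr4, PPh3) gives 1,1-dibromo-5-methylhexa-1,4-diene F4, and n-BuLi converts it into (5-methylhex-4-en-1-yn-1-yl)lithium F5. Oxidation of F5 with LiOOt-Bu gives ynolate 13, where the route is rejoined; silylation as in step 5 gives 14.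

Step 3. The C4–Br bond lies next to the ortho-substituted ring B, so substitution may be sluggish and reductive loss of bromine may compete under the hot copper–methoxide conditions.
Fallback: the oxygen is introduced through boron. Setting out from 6, Miyaura borylation (B2pin2, PdCl2(dppf), KOAc, dioxane, 90 °C) gives methyl 5-[4-methoxy-2-(methoxymethoxy)phenyl]-4-(4,4,5,5-tetramethyl-1,3,2-dioxaborolan-2-yl)furan-2-carboxylate F6. Oxidation (NaBO3, THF–H2O) gives methyl 4-hydroxy-5-[4-methoxy-2-(methoxymethoxy)phenyl]furan-2-carboxylate F7, which equilibrates with its furanone tautomer. O-Methylation (MeI, K2CO3, acetone) is favoured by the gain of furan aromaticity and returns the route at 7, which aqueous LiOH saponifies to 8.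

Step 8. Oxidative addition at the doubly flanked, electron-rich C4–O bond may be slow. That would leave room for sulfur–oxygen cleavage back to the phenol and for palladium hydride to shift the neighbouring prenyl double bond.
Fallback: the carbon–oxygen bond is replaced in two hydride-free stages. Setting out from 20, Miyaura borylation (B2pin2, PdCl2(dppf), KOAc, dioxane) gives 2-[3-methoxy-2-[4-methoxy-2-(methoxymethoxy)phenyl]-5-(3-methylbut-2-enyl)-6-(triisopropylsilyloxy)benzofuran-4-yl]-4,4,5,5-tetramethyl-1,3,2-dioxaborolane F8. Its di-ortho-substituted, electron-rich carbon–boron bond should undergo protodeboronation readily (AgNO3 cat., Et3N, aqueous EtOH, 80 °C), returning the route at 21.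

## Further compounds

F1 | step 6 | 2-[4-methoxy-5-[4-methoxy-2-(methoxymethoxy)phenyl]furan-2-yl]acetic acid | OC(=O)Cc1cc(OC)c(-c2ccc(OC)cc2OCOC)o1
F2 | step 6 | 2-[4-methoxy-5-[4-methoxy-2-(methoxymethoxy)phenyl]furan-2-yl]acetyl chloride | ClC(=O)Cc1cc(OC)c(-c2ccc(OC)cc2OCOC)o1
F3 | step 5 | 4-methylpent-3-enal | O=CCC=C(C)C
F4 | step 5 | 1,1-dibromo-5-methylhexa-1,4-diene | BrC(Br)=CCC=C(C)C
F5 | step 5 | (5-methylhex-4-en-1-yn-1-yl)lithium | [Li]C#CCC=C(C)C
F6 | step 3 | methyl 5-[4-methoxy-2-(methoxymethoxy)phenyl]-4-(4,4,5,5-tetramethyl-1,3,2-dioxaborolan-2-yl)furan-2-carboxylate | COC(=O)c1cc(B2OC(C)(C)C(C)(C)O2)c(-c2ccc(OC)cc2OCOC)o1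
F7 | step 3 | methyl 4-hydroxy-5-[4-methoxy-2-(methoxymethoxy)phenyl]furan-2-carboxylate | COC(=O)c1cc(O)c(-c2ccc(OC)cc2OCOC)o1
F8 | step 8 | 2-[3-methoxy-2-[4-methoxy-2-(methoxymethoxy)phenyl]-5-(3-methylbut-2-enyl)-6-(triisopropylsilyloxy)benzofuran-4-yl]-4,4,5,5-tetramethyl-1,3,2-dioxaborolane | COc1ccc(-c2oc3cc(O[Si](C(C)C)(C(C)C)C(C)C)c(CC=C(C)C)c(B4OC(C)(C)C(C)(C)O4)c3c2OC)c(OCOC)c1
A1 | alternative 1 | 7-(methoxymethoxy)-2,2-dimethyl-6-(3-methylbut-2-enyl)-4H-1,3-benzodioxin-4-one | CC1(C)OC(=O)c2cc(CC=C(C)C)c(OCOC)cc2O1
A2 | alternative 1 | [4-methoxy-2-(methoxymethoxy)benzyl]diphenylsulfonium trifluoromethanesulfonate | COCOc1cc(OC)ccc1C[S+](c1ccccc1)c1ccccc1.[O-]S(=O)(=O)C(F)(F)F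
A3 | alternative 1 | 6-(methoxymethoxy)-2-[4-methoxy-2-(methoxymethoxy)phenyl]-5-(3-methylbut-2-enyl)benzofuran-3(2H)-one (racemic) | O=C1C(c2ccc(OC)cc2OCOC)Oc2cc(OCOC)c(CC=C(C)C)cc21
A4 | alternative 2 | [methoxy[2-[[4-methoxy-2-(triisopropylsilyloxy)benzoyl]oxy]-5-(3-methylbut-2-enyl)-4-(triisopropylsilyloxy)phenyl]methyl]triphenylphosphonium tetrafluoroborate (racemic) | COC(c1cc(CC=C(C)C)c(O[Si](C(C)C)(C(C)C)C(C)C)cc1OC(=O)c1ccc(OC)cc1O[Si](C(C)C)(C(C)C)C(C)C)[P+](c1ccccc1)(c1ccccc1)c1ccccc1.F[B-](F)(F)F
A5 | alternative 2 | triisopropyl[[3-methoxy-2-[4-methoxy-2-(triisopropylsilyloxy)phenyl]-5-(3-methylbut-2-enyl)benzofuran-6-yl]oxy]silane | COc1ccc(-c2oc3cc(O[Si](C(C)C)(C(C)C)C(C)C)c(CC=C(C)C)cc3c2OC)c(O[Si](C(C)C)(C(C)C)C(C)C)c1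
A6 | alternative 3 | 2-(ethynyloxy)-2-[4-methoxy-2-(triisopropylsilyloxy)phenyl]-1-[4-(3-methylbut-2-enyl)furan-2-yl]ethanone (racemic) | C#COC(c1ccc(OC)cc1O[Si](C(C)C)(C(C)C)C(C)C)C(=O)c1cc(CC=C(C)C)co1
A7 | alternative 3 | 6-hydroxy-2-[4-methoxy-2-(triisopropylsilyloxy)phenyl]-5-(3-methylbut-2-enyl)benzofuran-3(2H)-one (racemic) | O=C1C(c2ccc(OC)cc2O[Si](C(C)C)(C(C)C)C(C)C)Oc2cc(O)c(CC=C(C)C)cc21
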